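0.168 min⁻¹ was the number I took from the delta and beta runs. It is my loss constant for the starting material (its apparent first-order rate constant): the logarithm of one over the fraction left, divided by the time. I worked with the fraction left and not the fraction made.

| flask | starting material | remark | time |
|---|---|---|---|
| delta | 0.036 M | run made earlier |  |
| beta | 0.16 M | run made earlier |  |
| Saturday's | 0.030 M |  | 30 min |
| Wednesday's | 0.040 M |  | 30 min |
| Monday's | 0.060 M |  | 30 min |
| Sunday's | 0.10 M |  | 30 min |

- delta (time / min: target / %, starting material / %): 5.00: 1.5, 40.6; 10.0: 6.2, 18.3; 15.0: 8.8, 7.7; 20.0: 14.7, 6.2; 25.0: 14.0, 1.5; 30.0: 17.7, 0.5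
- beta (time / min: target / %, starting material / %): 2.50: 0, 66.6; 4.00: 2.1, 48.9; 6.00: 2.9, 36.0; 10.0: 5.1, 18.9; 20.0: 12.4, 4.1; 30.0: 16.2, 1.2

(scatter of a reading: 1 percentage point)

- what was read earlier has a scatter of 1 percentage point, one standard deviation
- a reading or a percentage of target counts all its forms, free or not
- "hardly changes" means that all values lie within two and a half points (for a concentration: within two and a half percent of the largest)
- a reading of starting material is of its free form alone

- amount of target at the end, in percent of the starting material charged for Saturday's, Wednesday's, Monday's, Sunday's, in this order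
- the course of these numbers from the first flask to the last (falls all the way / falls, then rises / rises all the way / rises, then falls / hardly changes)

The first setting was the charge. At 10.0 min the delta run held 18.3 % and the beta run 18.9 %, a gap of 0.6 percentage points, which was less than the scatter of 1 point. Yet the beta charge was 4.44 times the delta charge. The constants from the two runs were about equal, so I used one constant for the four flasks. Saturday's charge lay below the delta charge, and the others lay between the two runs.

The second setting was the time. By hand, 0.168 min⁻¹ leaves 0.643 % at 30 min, so I expected nearly all of the starting material to have reacted in each of the four flasks. The fraction gone was not the fraction made, though: the delta run ended with 17.7 % of target, and 81.8 % of its charge was read as neither target nor free starting material. Target in the beta run rose by 11 points between 10.0 min and 30.0 min. That was more than the final gap between the runs, 1.5 points. The two final readings were close, so I committed to their mean, 16.9 %, in each flask, and to a row that hardly changes.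

The forecast gave 17.2 %, 17 %, 16.8 % and 16.5 %, a row that hardly changes, in its words “the later steps also look effectively first order”.

The flasks gave 17.2 %, 17.2 %, 17.2 % and 17.2 % of target, so the row hardly changes.

    starting material ⇌ intermediate C (K = 21.0, k = 8.80 × 10⁻⁴ s⁻¹)
    intermediate D ⇌ target (K = 0.740, k = 1.30 × 10⁻⁴ s⁻¹)
    starting material + target ⇌ idle adduct, settled at all times (K = 3.60 L mol⁻¹)
    starting material → intermediate B (k = 0.00140 s⁻¹)
    starting material → intermediate A (k = 5.60 × 10⁻⁴ s⁻¹)
    intermediate A → intermediate D (k = 1.70 × 10⁻⁴ s⁻¹)
    intermediate B ⇌ intermediate E (K = 1.40, k = 4.30 × 10⁻⁴ s⁻¹)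
    intermediate C → intermediate D (k = 7.70 × 10⁻⁴ s⁻¹)
    intermediate B → target (k = 4.00 × 10⁻⁴ s⁻¹)

Idle adduct, which the target figures include, stood at 0.0299 % in Saturday's and 0.104 % in Sunday's at 30.0 min. With 0.168 min⁻¹, I get 8.02 % of starting material left at 15.0 min, and Saturday's held 8.00 %. By my reckoning, the same constant brings free starting material under 2.00 % of the charge at 23.3 min, and Wednesday's took 23.7 min.

All runs were generated by integration with constants of no real substance; the scatter is artificial.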